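**Plan** (ring atoms: C1 = C=O, C2=C3, C4 = CHOH, C5 = C(OH)R, C6 = CH2; side chain C1'–C19')
- Retrosynthesis: the cyclohexenone is opened at C2=C3 (intramolecular Horner–Wadsworth–Emmons olefination), then cut at C5–C6 (aldol addition of an acetonylphosphonate dianion to a C5 ketone), at C5–C1' (Weinreb ketone synthesis) and at C15'–C16' (acetylide alkylation).
- Enabling feature: C1 and C3 are 1,5-related through C6–C5–C4, and in the precursor C2 lies between the C1 carbonyl and a phosphoryl group, so the C2 carbanion reaches a C3 aldehyde through a six-membered transition state that becomes the cyclohexenone ring.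
- Forward: side-chain bromide (three steps) → Grignard addition to an L-threonate-derived Weinreb amide → dianion aldol adds C6–C1–C2 → glycol cleavage unveils C3 → ring closure → desilylation.
- Stereochemistry: C4 is C2 of L-threonate (vitamin C pool); C5 is set by Felkin–Anh addition to the α-silyloxy ketone; the side-chain E-alkene comes from Na/NH3 reduction of an alkyne; the ring alkene is cis by ring constraint.

Key step: step 9

Step 1
Reactants: 1 15-bromopentadecan-1-ol; 2 but-1-yne
Product: 4 nonadec-16-yn-1-ol, via lithium butynide 3 (not isolated)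
Conditions: 2 (3 equiv), n-BuLi (2.5 equiv), THF, −78 °C; then 1, DMPU, −78 °C to rt
Reagents that add atoms: none
Why: SN2 alkylation of a lithium acetylide by a primary bromide, in which the first equivalent of acetylide only converts the hydroxyl into a spectator lithium alkoxide.

Step 2
Reactants: 4 nonadec-16-yn-1-ol
Product: 5 (16E)-nonadec-16-en-1-ol
Conditions: Na, NH3(l), THF, −33 °C; then NH4Cl
Reagents that add atoms: none
Why: Dissolving-metal reduction of an isolated internal alkyne, in which the trans vinyl radical anion/vinyl anion is protonated and so should give the E-alkene only.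

Step 3
Reactants: 5 (16E)-nonadec-16-en-1-ol
Product: 6 (3E)-19-bromononadec-3-ene
Conditions: CBr4, PPh3, CH2Cl2, 0 °C
Reagents that add atoms: carbon tetrabromide, BrC(Br)(Br)Br
Why: Appel bromination of a primary alcohol under neutral conditions that leave the remote alkene untouched.

Step 4
Reactants: 7 methyl 3,4-O-isopropylidene-L-threonate [methyl (2R)-[(4S)-2,2-dimethyl-1,3-dioxolan-4-yl](hydroxy)acetate]
Product: 8 methyl (2R)-[(tert-butyldimethylsilyl)oxy][(4S)-2,2-dimethyl-1,3-dioxolan-4-yl]acetate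
Conditions: TBSCl, imidazole, DMF, rt
Reagents that add atoms: tert-butyldimethylsilyl chloride, CC(C)(C)[Si](C)(C)Cl
Why: Standard silylation of the free secondary hydroxyl, which installs a bulky, non-chelating group on the future O4 that also keeps the C4–C5 bond safe in the later glycol cleavage.

Step 5
Reactants: 8 methyl (2R)-[(tert-butyldimethylsilyl)oxy][(4S)-2,2-dimethyl-1,3-dioxolan-4-yl]acetate
Product: 9 (2R)-2-[(tert-butyldimethylsilyl)oxy]-2-[(4S)-2,2-dimethyl-1,3-dioxolan-4-yl]-N-methoxy-N-methylacetamide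
Conditions: MeNH(OMe)·HCl, i-PrMgCl, THF, −20 °C
Reagents that add atoms: N,O-dimethylhydroxylamine hydrochloride, CNOC.Cl
Why: Direct ester aminolysis by the chloromagnesium amide (Weinreb amide formation) at low temperature, which should not epimerise the α-silyloxy centre.

Step 6
Reactants: 6 (3E)-19-bromononadec-3-ene; 9 (2R)-2-[(tert-butyldimethylsilyl)oxy]-2-[(4S)-2,2-dimethyl-1,3-dioxolan-4-yl]-N-methoxy-N-methylacetamide
Product: 11 (1R,18E)-1-[(tert-butyldimethylsilyl)oxy]-1-[(4S)-2,2-dimethyl-1,3-dioxolan-4-yl]henicos-18-en-2-one, via alkenylmagnesium bromide 10 (not isolated)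
Conditions: 6, Mg, cat. I2, THF, 40 °C; then 9, THF, 0 °C; aq. NH4Cl
Reagents that add atoms: none
Why: Weinreb ketone synthesis, in which the stable magnesium chelate of the tetrahedral adduct prevents over-addition and releases the C5 ketone only on work-up.

Step 7
Reactants: 11 (1R,18E)-1-[(tert-butyldimethylsilyl)oxy]-1-[(4S)-2,2-dimethyl-1,3-dioxolan-4-yl]henicos-18-en-2-one; 12 dimethyl (2-oxopropyl)phosphonate
Product: 14 dimethyl [(4S,20E)-4-{(R)-[(tert-butyldimethylsilyl)oxy][(4S)-2,2-dimethyl-1,3-dioxolan-4-yl]methyl}-4-hydroxy-2-oxotricos-20-en-1-yl]phosphonate, via phosphonate dianion 13 (not isolated)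
Conditions: 12, NaH, THF, 0 °C; n-BuLi, 0 °C; then 11, −78 °C; AcOH, −78 °C
Reagents that add atoms: none
Why: Aldol addition of the terminal carbanion of the β-ketophosphonate dianion to the ketone, which should follow the Felkin–Anh model (C4–OSi bond antiperiplanar to the nucleophile, attack past the C4 hydrogen; the silyl ether does not chelate, and any 1,3-coordination through the dioxolane oxygen exposes the same face) and so set C5 as S, the cold acetic acid quench preventing retro-aldol reversal.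

Step 8
Reactants: 14 dimethyl [(4S,20E)-4-{(R)-[(tert-butyldimethylsilyl)oxy][(4S)-2,2-dimethyl-1,3-dioxolan-4-yl]methyl}-4-hydroxy-2-oxotricos-20-en-1-yl]phosphonate
Product: 15 dimethyl [(4S,20E)-4-{(1S)-1-[(tert-butyldimethylsilyl)oxy]-2-oxoethyl}-4-hydroxy-2-oxotricos-20-en-1-yl]phosphonate
Conditions: H5IO6, EtOAc, 0 °C to rt
Reagents that add atoms: none
Why: One-pot hydrolysis of the terminal isopropylidene acetal and glycol cleavage by periodic acid, which unveils the C3 aldehyde while the silylated O4 protects the C4–C5 bond and the alkene, silyl ether and ketophosphonate are inert.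

Step 9
Reactants: 15 dimethyl [(4S,20E)-4-{(1S)-1-[(tert-butyldimethylsilyl)oxy]-2-oxoethyl}-4-hydroxy-2-oxotricos-20-en-1-yl]phosphonate
Product: 16 (4R,5S)-4-[(tert-butyldimethylsilyl)oxy]-5-hydroxy-5-[(16E)-nonadec-16-en-1-yl]cyclohex-2-en-1-one
Conditions: LiCl, i-Pr2NEt, MeCN (0.01 M), rt
Reagents that add atoms: none
Why: Lithium-assisted deprotonation of the doubly activated C2 methylene (between the C1 ketone and the phosphoryl group) by the tertiary amine gives a stabilised carbanion that adds to the C3 aldehyde, and the oxaphosphetane collapses with loss of dimethyl phosphate to form the C2=C3 double bond. The closest known reaction type is the intramolecular Horner–Wadsworth–Emmons olefination of ω-oxo β-ketophosphonates to polyoxygenated cyclohex-2-enones under LiCl/amine conditions. The six-membered ring closes in the 6-(enolendo)-exo-trig mode, possible because C1 and C3 are 1,5-related through C6–C5–C4, and the ring enforces the cis alkene. No stereocenter is created; C4 and C5 are carried over from 15. The step needs chemoselective deprotonation at C2 in the presence of the epimerisable C4–H, the C6 methylene and the free tertiary C5 hydroxyl (retro-aldol, β-elimination), which the far higher acidity of the phosphonate methylene, the weak non-alkoxide base and the fast intramolecular capture of the aldehyde should secure.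

Step 10
Reactants: 16 (4R,5S)-4-[(tert-butyldimethylsilyl)oxy]-5-hydroxy-5-[(16E)-nonadec-16-en-1-yl]cyclohex-2-en-1-one
Product: 17 (4R,5S)-4,5-dihydroxy-5-[(16E)-nonadec-16-en-1-yl]cyclohex-2-en-1-one
Conditions: HF·pyridine, pyridine, THF, 0 °C to rt
Reagents that add atoms: none
Why: Fluoride-mediated cleavage of the secondary silyl ether under buffered conditions that avoid the basic medium in which the β-hydroxy enone could eliminate and aromatise.

**Compound list**
1 | 15-bromopentadecan-1-ol | BrCCCCCCCCCCCCCCCO | starting material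
2 | but-1-yne | CCC#C | starting material
3 | lithium but-1-yn-1-ide | [Li+].[C-]#CCC | intermediate
4 | nonadec-16-yn-1-ol | CCC#CCCCCCCCCCCCCCCCO | intermediate
5 | (16E)-nonadec-16-en-1-ol | CC/C=C/CCCCCCCCCCCCCCCO | intermediate
6 | (3E)-19-bromononadec-3-ene | CC/C=C/CCCCCCCCCCCCCCCBr | intermediate
7 | methyl 3,4-O-isopropylidene-L-threonate | COC(=O)[C@H](O)[C@@H]1COC(C)(C)O1 | starting material
8 | methyl (2R)-[(tert-butyldimethylsilyl)oxy][(4S)-2,2-dimethyl-1,3-dioxolan-4-yl]acetate | COC(=O)[C@H](O[Si](C)(C)C(C)(C)C)[C@@H]1COC(C)(C)O1 | intermediate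
9 | (2R)-2-[(tert-butyldimethylsilyl)oxy]-2-[(4S)-2,2-dimethyl-1,3-dioxolan-4-yl]-N-methoxy-N-methylacetamide | CON(C)C(=O)[C@H](O[Si](C)(C)C(C)(C)C)[C@@H]1COC(C)(C)O1 | intermediate
10 | [(16E)-nonadec-16-en-1-yl]magnesium bromide | CC/C=C/CCCCCCCCCCCCCCC[Mg]Br | intermediate
11 | (1R,18E)-1-[(tert-butyldimethylsilyl)oxy]-1-[(4S)-2,2-dimethyl-1,3-dioxolan-4-yl]henicos-18-en-2-one | CC/C=C/CCCCCCCCCCCCCCCC(=O)[C@H](O[Si](C)(C)C(C)(C)C)[C@@H]1COC(C)(C)O1 | intermediate
12 | dimethyl (2-oxopropyl)phosphonate | CC(=O)CP(=O)(OC)OC | starting material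
13 | lithium sodium 1,3-dianion of dimethyl (2-oxopropyl)phosphonate | [Li+].[Na+].[CH2-]C(=O)[CH-]P(=O)(OC)OC | intermediate
14 | dimethyl [(4S,20E)-4-{(R)-[(tert-butyldimethylsilyl)oxy][(4S)-2,2-dimethyl-1,3-dioxolan-4-yl]methyl}-4-hydroxy-2-oxotricos-20-en-1-yl]phosphonate | CC/C=C/CCCCCCCCCCCCCCC[C@](O)(CC(=O)CP(=O)(OC)OC)[C@H](O[Si](C)(C)C(C)(C)C)[C@@H]1COC(C)(C)O1 | intermediate
15 | dimethyl [(4S,20E)-4-{(1S)-1-[(tert-butyldimethylsilyl)oxy]-2-oxoethyl}-4-hydroxy-2-oxotricos-20-en-1-yl]phosphonate | CC/C=C/CCCCCCCCCCCCCCC[C@](O)(CC(=O)CP(=O)(OC)OC)[C@H](O[Si](C)(C)C(C)(C)C)C=O | intermediate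
16 | (4R,5S)-4-[(tert-butyldimethylsilyl)oxy]-5-hydroxy-5-[(16E)-nonadec-16-en-1-yl]cyclohex-2-en-1-one | CC/C=C/CCCCCCCCCCCCCCC[C@]1(O)CC(=O)C=C[C@H]1O[Si](C)(C)C(C)(C)C | intermediate
17 | (4R,5S)-4,5-dihydroxy-5-[(16E)-nonadec-16-en-1-yl]cyclohex-2-en-1-one | CC/C=C/CCCCCCCCCCCCCCC[C@]1(O)CC(=O)C=C[C@H]1O | target

**Step count and risks**

Total step count: 10. Longest linear sequence: 8 steps (1, 2, 3, 6, 7, 8, 9, 10) from 15-bromopentadecan-1-ol; the threonate branch (4, 5) joins at step 6.

Steps most likely to fail: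

Step 7. What may go wrong: enolisation of ketone 11 by the strongly basic dianion instead of addition, and erosion of Felkin–Anh facial selectivity (competing chelation through O4 would give the C5 epimer). The fallback reverses the bond order so that the side chain enters last under Cram-chelate control; it sets out from 7 and returns to the route at 17. Compound 7 is protected as methyl (2R)-[(4S)-2,2-dimethyl-1,3-dioxolan-4-yl][(4-methoxybenzyl)oxy]acetate F1 (4-methoxybenzyl trichloroacetimidate, cat. CSA, CH2Cl2) and converted into the Weinreb amide F2 (MeNH(OMe)·HCl, i-PrMgCl, THF). Allylmagnesium bromide (THF, −78 °C) gives the allyl ketone F3. Grignard reagent 10 (THF, −78 °C) should then add to the magnesium chelate between the ketone oxygen and the 4-methoxybenzyl ether oxygen from the face of the C4 hydrogen, giving the tertiary alcohol F4 with the same (4R,5S) array. Tsuji–Wacker oxidation of the terminal alkene (PdCl2, CuCl, O2, DMF/H2O; the internal E-alkene reacts much more slowly) gives the methyl ketone F5, and H5IO6 (EtOAc) gives the keto aldehyde F6. Intramolecular aldol condensation (cat. piperidinium acetate, toluene, 40 °C) closes the same C2–C3 bond to give the 4-methoxybenzyl-protected enone F7, and DDQ (CH2Cl2/pH 7 buffer) gives 17.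

Step 9. What may go wrong: retro-aldol cleavage or β-elimination at the free tertiary C5 carbinol, or epimerisation at C4 next to the aldehyde, before the ring closes. The fallback ties O4 and O5 into a ring before the olefination; it sets out from 14 and returns to the route at 17. Compound 14 is desilylated (TBAF, AcOH, THF) to the diol F8, and 2,2-dimethoxypropane with PPTS (CH2Cl2) gives the bis-acetonide F9. H5IO6 (EtOAc, 0 °C) should cleave only the terminal acetonide to give the aldehyde F10. The same LiCl/i-Pr2NEt olefination gives the cis-fused acetonide enone F11, which carries no free β-hydroxyl, and aqueous AcOH (rt) gives 17.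

Step 10. What may go wrong: acid- or fluoride-induced dehydration of the β-hydroxy enone and aromatisation to the 3-alkylphenol during removal of the silyl ether. The fallback changes the order of events so that the enone never meets fluoride; it sets out from 15 and returns to the route at 17. Compound 15 is desilylated first (HF·pyridine, THF, 0 °C) to the α-hydroxy aldehyde F12 (hydrate or lactol forms expected), and the LiCl/i-Pr2NEt olefination (MeCN, rt) is run last to give 17 directly.

Further compounds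
F1 | step 7 | methyl (2R)-[(4S)-2,2-dimethyl-1,3-dioxolan-4-yl][(4-methoxybenzyl)oxy]acetate | COC(=O)[C@H](OCc1ccc(OC)cc1)[C@@H]1COC(C)(C)O1
F2 | step 7 | (2R)-2-[(4S)-2,2-dimethyl-1,3-dioxolan-4-yl]-N-methoxy-2-[(4-methoxybenzyl)oxy]-N-methylacetamide | CON(C)C(=O)[C@H](OCc1ccc(OC)cc1)[C@@H]1COC(C)(C)O1
F3 | step 7 | (1R)-1-[(4S)-2,2-dimethyl-1,3-dioxolan-4-yl]-1-[(4-methoxybenzyl)oxy]pent-4-en-2-one | C=CCC(=O)[C@H](OCc1ccc(OC)cc1)[C@@H]1COC(C)(C)O1
F4 | step 7 | (4S,20E)-4-{(R)-[(4S)-2,2-dimethyl-1,3-dioxolan-4-yl][(4-methoxybenzyl)oxy]methyl}tricosa-1,20-dien-4-ol | CC/C=C/CCCCCCCCCCCCCCC[C@](O)(CC=C)[C@H](OCc1ccc(OC)cc1)[C@@H]1COC(C)(C)O1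
F5 | step 7 | (4S,20E)-4-{(R)-[(4S)-2,2-dimethyl-1,3-dioxolan-4-yl][(4-methoxybenzyl)oxy]methyl}-4-hydroxytricos-20-en-2-one | CC/C=C/CCCCCCCCCCCCCCC[C@](O)(CC(C)=O)[C@H](OCc1ccc(OC)cc1)[C@@H]1COC(C)(C)O1
F6 | step 7 | (2S,3S,19E)-3-hydroxy-2-[(4-methoxybenzyl)oxy]-3-(2-oxopropyl)docos-19-enal | CC/C=C/CCCCCCCCCCCCCCC[C@](O)(CC(C)=O)[C@H](OCc1ccc(OC)cc1)C=O
F7 | step 7 | (4R,5S)-5-hydroxy-4-[(4-methoxybenzyl)oxy]-5-[(16E)-nonadec-16-en-1-yl]cyclohex-2-en-1-one | CC/C=C/CCCCCCCCCCCCCCC[C@]1(O)CC(=O)C=C[C@H]1OCc1ccc(OC)cc1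
F8 | step 9 | dimethyl [(4S,20E)-4-{(R)-[(4S)-2,2-dimethyl-1,3-dioxolan-4-yl](hydroxy)methyl}-4-hydroxy-2-oxotricos-20-en-1-yl]phosphonate | CC/C=C/CCCCCCCCCCCCCCC[C@](O)(CC(=O)CP(=O)(OC)OC)[C@H](O)[C@@H]1COC(C)(C)O1
F9 | step 9 | dimethyl {3-[(4S,5R)-5-[(4S)-2,2-dimethyl-1,3-dioxolan-4-yl]-2,2-dimethyl-4-[(16E)-nonadec-16-en-1-yl]-1,3-dioxolan-4-yl]-2-oxopropyl}phosphonate | CC/C=C/CCCCCCCCCCCCCCC[C@@]2(CC(=O)CP(=O)(OC)OC)OC(C)(C)O[C@@H]2[C@@H]1COC(C)(C)O1
F10 | step 9 | dimethyl {3-[(4S,5S)-5-formyl-2,2-dimethyl-4-[(16E)-nonadec-16-en-1-yl]-1,3-dioxolan-4-yl]-2-oxopropyl}phosphonate | CC/C=C/CCCCCCCCCCCCCCC[C@@]1(CC(=O)CP(=O)(OC)OC)OC(C)(C)O[C@@H]1C=O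
F11 | step 9 | (3aR,7aS)-2,2-dimethyl-7a-[(16E)-nonadec-16-en-1-yl]-7,7a-dihydro-1,3-benzodioxol-6(3aH)-one | CC/C=C/CCCCCCCCCCCCCCC[C@]12CC(=O)C=C[C@H]1OC(C)(C)O2
F12 | step 10 | dimethyl [(4S,20E)-4-hydroxy-4-[(1S)-1-hydroxy-2-oxoethyl]-2-oxotricos-20-en-1-yl]phosphonate | CC/C=C/CCCCCCCCCCCCCCC[C@](O)(CC(=O)CP(=O)(OC)OC)[C@H](O)C=O
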